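**Strategy.** The route rests on cutting the C1–C14 bond of the 14-membered carbocycle (C1–C14 ring carbons; C15=C17 exocyclic methylene, C16 lactone carbonyl). A primary C14 radical, released from an iodide, closes the macrocycle by adding to C1, the β-carbon of a γ-alkenyl butenolide, anti to the C2 substituent; loss of a phenylthiyl radical from C17 then unveils the C15=C17 methylene. One operation thus gives the carbocycle, the C1 stereocentre and the trans-fused α-methylene-γ-butyrolactone (ring O–C2–C1–C15–C16), the feature exploited. The precursor is a farnesol-derived seco chain carrying the complete C11–C12 epoxide, C13 acetate, C14 iodide and a C2-configured 3-(phenylthiomethyl)butenolide.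

Key step: step 14

Remark: ring locants C1–C20 are used for all open-chain intermediates and CIP descriptors are quoted per compound (priorities at C2, C12 and C13 change with the substituents); the C13 acetate is threo to the trans-11,12-epoxide, so the erythro-selective directed epoxidation is followed by inversion at C13, and sulfur is introduced only after the peroxide step (TBS = tert-butyldimethylsilyl).

Step 1
Reactants: 1 (2E,6E)-farnesol
Product: 2 (2E,6E)-farnesyl TBS ether
Conditions: TBSCl, imidazole, DMF, 0 °C to rt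
Reagents that add atoms: tert-butyldimethylsilyl chloride, CC(C)(C)[Si](C)(C)Cl
Why: Routine silylation of the primary allylic alcohol masks the future C2 oxygen through the oxidative and organometallic steps.

Step 2
Reactants: 2 (2E,6E)-farnesyl TBS ether
Product: 4 (2E,6E,10E)-12-(TBS-oxy)-2,6,10-trimethyldodeca-2,6,10-trienal (C13 enal), via allylic alcohol 3 (not isolated)
Conditions: SeO2 (0.3 equiv), t-BuOOH, salicylic acid (cat.), CH2Cl2, 0 °C to rt; work-up; crude mixture, MnO2, CH2Cl2, rt
Reagents that add atoms: tert-butyl hydroperoxide, CC(C)(C)OO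
Why: Riley allylic oxidation (ene reaction, then [2,3]-shift) attacks the terminal, most electron-rich trisubstituted alkene at its (E)-methyl group, and MnO2 converges the alcohol/aldehyde mixture on the (E)-enal.

Step 3
Reactants: 4 C13 enal; 5 (chloromethyl)(isopropoxy)dimethylsilane
Product: 8 rac-(3E,7E,11E)-13-(TBS-oxy)-3,7,11-trimethyltrideca-3,7,11-triene-1,2-diol (C13,C14-diol), via Grignard reagent 6 (not isolated), via β-hydroxysilane 7 (not isolated)
Conditions: 5, Mg, THF, rt; add 4, 0 °C; NH4Cl aq; crude adduct, KF, KHCO3, 30% H2O2, THF/MeOH, rt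
Reagents that add atoms: hydrogen peroxide, OO
Why: Grignard 1,2-addition of a hydroxymethyl-anion equivalent to the enal followed by Tamao oxidation of the C–Si bond installs C14 as CH2OH; C13 is formed racemic and is resolved in step 5.

Step 4
Reactants: 8 rac-C13,C14-diol
Product: 9 rac-(3E,7E,11E)-1,13-bis(TBS-oxy)-3,7,11-trimethyltrideca-3,7,11-trien-2-ol (C14–OTBS, C13–OH free)
Conditions: TBSCl (1.05 equiv), imidazole, CH2Cl2, −20 to 0 °C
Reagents that add atoms: tert-butyldimethylsilyl chloride, CC(C)(C)[Si](C)(C)Cl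
Why: Sterically controlled silylation of the primary hydroxyl of the 1,2-diol leaves the secondary allylic C13–OH free to direct the epoxidation.

Step 5
Reactants: 9 rac-allylic alcohol
Product: 10 (11R,12R,13R)-erythro epoxy alcohol (trans-11,12-epoxide, C13–OH free, C2 and C14 as TBS ethers)
Conditions: Ti(OiPr)4 (0.2 equiv), D-(−)-diisopropyl tartrate (0.3 equiv), t-BuOOH (0.55 equiv), 4 Å molecular sieves, CH2Cl2, −20 °C
Reagents that add atoms: tert-butyl hydroperoxide, CC(C)(C)OO
Why: Sharpless asymmetric epoxidation run as a kinetic resolution: with the D-(−)-tartrate the (13S)-enantiomer of 9 should be epoxidised fast on the alkene face that gives the epoxide geometry of the target, hydroxyl-directed delivery under A(1,2) strain from the C12 methyl being erythro, so C11, C12 and C13 are set together and the slow enantiomer is removed by chromatography.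

Step 6
Reactants: 10 erythro epoxy alcohol
Product: 11 (11R,12S,13S)-threo epoxy acetate (C13 inverted, C2 and C14 as TBS ethers)
Conditions: AcOH, PPh3, DIAD, toluene, 0 °C to rt
Reagents that add atoms: acetic acid, CC(=O)O
Why: Mitsunobu reaction: SN2 displacement of the C13 oxyphosphonium by acetate inverts C13 and gives the threo acetate of the target under near-neutral conditions that spare the epoxide.

Step 7
Reactants: 11 threo epoxy acetate
Product: 12 (11R,12S,13S)-epoxy acetate diol (C2–OH and C14–OH free)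
Conditions: HF·pyridine, pyridine, THF, 0 °C to rt
Reagents that add atoms: none
Why: Fluoride cleavage of both primary silyl ethers in a buffered, non-basic medium should avoid C13-to-C14 acetyl migration and epoxide opening.

Step 8
Reactants: 12 epoxy acetate diol
Product: 13 (11R,12S,13S)-C2 (E)-enal with free C14–OH
Conditions: MnO2, CH2Cl2, rt
Reagents that add atoms: none
Why: MnO2 oxidises only the allylic C2 alcohol, which differentiates the two primary hydroxyls without a protecting group.

Step 9
Reactants: 13 hydroxy enal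
Product: 14 (11R,12S,13R)-C14 iodide C2 enal
Conditions: I2, PPh3, imidazole, CH2Cl2, 0 °C
Reagents that add atoms: iodine, II
Why: Appel-type iodination (SN2 of iodide on the C14 alkoxyphosphonium) converts the primary alcohol at once, and the imidazole buffer protects epoxide, acetate and enal.

Step 10
Reactants: 14 iodo enal; 15 vinylmagnesium bromide
Product: 17 (2R,11R,12S,13R)-C2 vinyl carbinol (bis-allylic alcohol), via divinylzinc 16 (not isolated)
Conditions: CH2=CHMgBr, ZnCl2, THF; 1,4-dioxane, filter (gives Zn(CH=CH2)2); (+)-MIB [(2R)-3-exo-morpholinoisoborneol, 10 mol%], toluene, −30 to 0 °C; add 14; NH4Cl aq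
Reagents that add atoms: none
Why: Amino-alcohol-catalysed enantioselective 1,2-addition of a vinylzinc reagent to the enal, the (+)-ligand directing vinyl to the Re face to set C2 (R here, the geometry that reads S in the lactone), while the mild organozinc tolerates acetate, epoxide and iodide.

Step 11
Reactants: 18 2-(bromomethyl)acrylic acid; 19 thiophenol
Product: 20 2-[(phenylsulfanyl)methyl]prop-2-enoic acid
Conditions: Et3N (2.2 equiv), THF, 0 °C to rt; 1 M HCl
Reagents that add atoms: none
Why: Thiolate substitution of the activated allylic bromide (direct or by addition–elimination, both giving the same acid) is a standard reaction.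

Step 12
Reactants: 17 C2 vinyl carbinol; 20 2-[(phenylsulfanyl)methyl]prop-2-enoic acid
Product: 21 (2R,11R,12S,13R)-2-(phenylthiomethyl)acrylate ester of 17
Conditions: DCC, DMAP (cat.), CH2Cl2, 0 °C to rt
Reagents that add atoms: none
Why: Steglich esterification acylates the bis-allylic alcohol under neutral conditions without ionising it, with retention at C2.

Step 13
Reactants: 21 acrylate ester
Product: 22 (2S,11R,12S,13R)-seco C14 iodide with the 3-(phenylthiomethyl)butenolide (epoxy acetate intact)
Conditions: second-generation Hoveyda–Grubbs catalyst RuCl2(=CH-C6H4-2-OiPr)(H2IMes) (10 mol%), toluene (0.005 M), 80 °C, argon sparge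
Reagents that add atoms: none
Why: Ring-closing metathesis of the C1 vinyl group with the 2-substituted acrylate closes the butenolide (C1=C15) with loss of ethylene; the hindered C3=C4 and C7=C8 alkenes should not compete and a ring through the (E)-C3=C4 alkene cannot form.

Step 14
Reactants: 22 seco C14 iodide
Product: 23 CNP0146076.5, (1R,2S,3E,7E,11R,12S,13S)-13-acetoxy-11,12-epoxycembra-3,7,15(17)-trien-16,2-olide
Conditions: (Bu3Sn)2 (3 equiv), hν (sunlamp, Pyrex), benzene (0.002 M), 80 °C
Reagents that add atoms: none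
Why: Proposed new method: Bu3Sn• from photolysed (Bu3Sn)2 abstracts iodine from C14, the nucleophilic primary radical adds to the electron-poor β-carbon C1 of the butenolide, and the lactone-stabilised C15 radical expels PhS• from C17 (β-scission) to leave the C15=C17 methylene, PhS• then cleaving the ditin to return Bu3Sn•, so that no hydride donor can quench the C14 radical before it cyclises. The closest known reactions are tin-mediated radical macrocyclisations of ω-iodoalkyl enones and acrylates and the intermolecular allyl-transfer (SH2′) reactions of alkyl iodides with allyl phenyl sulfides or 2-(phenylthiomethyl)acrylates under hexabutylditin; merging them in one ring closure onto a butenolide is the untested part. The 14-membered carbocycle closes in the 14-exo-trig mode, C15 staying outside the new ring. The new stereocentre C1 is controlled by C2: the C1–C14 bond should form on the butenolide face anti to the C2 alkenyl group, giving the trans C1/C2 lactone (1R). The step needs cyclisation to outrun hydrogen-atom shifts, 1,2-acetoxy migration and intermolecular addition; polarity matching, the single activated alkene, the (E)-alkenes and trans-epoxide that stiffen the chain and hold C13 away from the C9 and C10 hydrogens, the radical sitting one carbon removed from the oxirane, and the 0.002 M dilution are relied on for this.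

**Compound list**

1 | (2E,6E)-farnesol | CC(C)=CCC/C(C)=C/CC/C(C)=C/CO | starting material
2 | (2E,6E)-farnesyl tert-butyldimethylsilyl ether | CC(C)=CCC/C(C)=C/CC/C(C)=C/CO[Si](C)(C)C(C)(C)C | intermediate
3 | (2E,6E,10E)-12-(TBS-oxy)-2,6,10-trimethyldodeca-2,6,10-trien-1-ol | CC(C)(C)[Si](C)(C)OC/C=C(\C)CC/C=C(\C)CC/C=C(\C)CO | intermediate
4 | (2E,6E,10E)-12-(TBS-oxy)-2,6,10-trimethyldodeca-2,6,10-trienal | CC(C)(C)[Si](C)(C)OC/C=C(\C)CC/C=C(\C)CC/C=C(\C)C=O | intermediate
5 | (chloromethyl)(isopropoxy)dimethylsilane | CC(C)O[Si](C)(C)CCl | starting material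
6 | [(isopropoxydimethylsilyl)methyl]magnesium chloride | CC(C)O[Si](C)(C)C[Mg]Cl | intermediate
7 | rac-(3E,7E,11E)-13-(TBS-oxy)-1-(isopropoxydimethylsilyl)-3,7,11-trimethyltrideca-3,7,11-trien-2-ol | CC(C)(C)[Si](C)(C)OC/C=C(\C)CC/C=C(\C)CC/C=C(\C)C(O)C[Si](C)(C)OC(C)C | intermediate
8 | rac-(3E,7E,11E)-13-(TBS-oxy)-3,7,11-trimethyltrideca-3,7,11-triene-1,2-diol | CC(C)(C)[Si](C)(C)OC/C=C(\C)CC/C=C(\C)CC/C=C(\C)C(O)CO | intermediate
9 | rac-(3E,7E,11E)-1,13-bis(TBS-oxy)-3,7,11-trimethyltrideca-3,7,11-trien-2-ol | CC(C)(C)[Si](C)(C)OC/C=C(\C)CC/C=C(\C)CC/C=C(\C)C(O)CO[Si](C)(C)C(C)(C)C | intermediate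
10 | (1R)-2-(TBS-oxy)-1-{(2R,3R)-2-methyl-3-[(3E,7E)-3,7-dimethyl-9-(TBS-oxy)nona-3,7-dien-1-yl]oxiran-2-yl}ethan-1-ol (ring locants 11R,12R,13R; erythro) | CC(C)(C)[Si](C)(C)OC/C=C(\C)CC/C=C(\C)CC[C@H]1O[C@]1(C)[C@H](O)CO[Si](C)(C)C(C)(C)C | intermediate
11 | (1S)-2-(TBS-oxy)-1-{(2S,3R)-2-methyl-3-[(3E,7E)-3,7-dimethyl-9-(TBS-oxy)nona-3,7-dien-1-yl]oxiran-2-yl}ethyl acetate (11R,12S,13S; threo) | CC(C)(C)[Si](C)(C)OC/C=C(\C)CC/C=C(\C)CC[C@H]1O[C@]1(C)[C@@H](OC(C)=O)CO[Si](C)(C)C(C)(C)C | intermediate
12 | (1S)-2-hydroxy-1-{(2S,3R)-3-[(3E,7E)-9-hydroxy-3,7-dimethylnona-3,7-dien-1-yl]-2-methyloxiran-2-yl}ethyl acetate (11R,12S,13S) | OC/C=C(\C)CC/C=C(\C)CC[C@H]1O[C@]1(C)[C@@H](OC(C)=O)CO | intermediate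
13 | (1S)-2-hydroxy-1-{(2S,3R)-3-[(3E,7E)-3,7-dimethyl-9-oxonona-3,7-dien-1-yl]-2-methyloxiran-2-yl}ethyl acetate (11R,12S,13S) | O=C/C=C(\C)CC/C=C(\C)CC[C@H]1O[C@]1(C)[C@@H](OC(C)=O)CO | intermediate
14 | (1R)-2-iodo-1-{(2S,3R)-3-[(3E,7E)-3,7-dimethyl-9-oxonona-3,7-dien-1-yl]-2-methyloxiran-2-yl}ethyl acetate (11R,12S,13R) | O=C/C=C(\C)CC/C=C(\C)CC[C@H]1O[C@]1(C)[C@@H](OC(C)=O)CI | intermediate
15 | vinylmagnesium bromide | C=C[Mg]Br | starting material
16 | divinylzinc | C=C[Zn]C=C | intermediate
17 | (1R)-1-{(2S,3R)-3-[(3E,7E,9R)-9-hydroxy-3,7-dimethylundeca-3,7,10-trien-1-yl]-2-methyloxiran-2-yl}-2-iodoethyl acetate (2R,11R,12S,13R) | C=C[C@@H](O)/C=C(\C)CC/C=C(\C)CC[C@H]1O[C@]1(C)[C@@H](OC(C)=O)CI | intermediate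
18 | 2-(bromomethyl)acrylic acid | C=C(CBr)C(=O)O | starting material
19 | thiophenol | Sc1ccccc1 | starting material
20 | 2-[(phenylsulfanyl)methyl]prop-2-enoic acid | C=C(CSc1ccccc1)C(=O)O | intermediate
21 | (3R,4E,8E)-11-{(2R,3S)-3-[(1R)-1-acetoxy-2-iodoethyl]-3-methyloxiran-2-yl}-5,9-dimethylundeca-1,4,8-trien-3-yl 2-[(phenylsulfanyl)methyl]prop-2-enoate (2R,11R,12S,13R) | C=C(CSc1ccccc1)C(=O)O[C@H](C=C)/C=C(\C)CC/C=C(\C)CC[C@H]1O[C@]1(C)[C@@H](OC(C)=O)CI | intermediate
22 | (1R)-2-iodo-1-{(2S,3R)-2-methyl-3-[(3E,7E)-3,7-dimethyl-8-{(2S)-5-oxo-4-[(phenylsulfanyl)methyl]-2,5-dihydrofuran-2-yl}octa-3,7-dien-1-yl]oxiran-2-yl}ethyl acetate (2S,11R,12S,13R) | O=C1O[C@@H](/C=C(\C)CC/C=C(\C)CC[C@H]2O[C@]2(C)[C@@H](OC(C)=O)CI)C=C1CSc1ccccc1 | intermediate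
23 | CNP0146076.5, (1R,2S,3E,7E,11R,12S,13S)-13-acetoxy-11,12-epoxycembra-3,7,15(17)-trien-16,2-olide | C=C1C(=O)O[C@H]2/C=C(\C)CC/C=C(\C)CC[C@H]3O[C@]3(C)[C@@H](OC(C)=O)C[C@H]12 | target

**Step count.** Total: 14 steps. Longest linear sequence: 13 steps (steps 1–10 and 12–14).

**Steps most likely to fail**

1. Step 14 (Proposed new method). The 14-membered ring closure may be too slow, so that the C14 radical is consumed by hydrogen-atom shifts, 1,2-acetoxy migration or intermolecular addition before it reaches C1. Fallback with known chemistry, setting out from 4 and returning at 23: the carbocycle is closed by alkene metathesis across C1=C14 and the lactone is then annulated by a fast 5-exo radical cyclisation.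
   - Enal 4 takes up vinylmagnesium bromide 15 (THF, −78 °C) to give the racemic C13 vinyl carbinol F1.
   - Sharpless kinetic resolution (Ti(OiPr)4, D-(−)-diisopropyl tartrate, t-BuOOH) gives the erythro epoxy alcohol F2, and Mitsunobu inversion with acetic acid gives the threo allylic acetate F3.
   - HF·pyridine frees the C2 allylic alcohol F4, MnO2 gives the enal F5, and the vinylzinc addition used in step 10 gives the C2 vinyl carbinol F6, now a 1,ω-diene.
   - Ring-closing metathesis (second-generation Grubbs catalyst RuCl2(=CHPh)(H2IMes)(PCy3), CH2Cl2, 0.001 M, reflux) should give the macrocyclic allylic alcohol F7; either C1=C14 geometry serves.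
   - Esterification with propiolic acid (DCC, CH2Cl2, −20 °C) gives the propiolate F8.
   - Slow addition of Bu3SnH with AIBN (benzene, 80 °C) adds Bu3Sn• to the alkyne terminus; the C15 vinyl radical cyclises 5-exo onto C1 anti to the C3 substituent (allylic-strain control) and the C14 radical is reduced, giving the α-(stannylmethylene) lactone F9.
   - Protodestannylation (pyridinium p-toluenesulfonate, wet CH2Cl2) gives 23.

2. Step 13. Coordination of the sulfide to ruthenium, together with slow closure onto the 2-substituted acrylate, may arrest the catalyst so that only cross-metathesis dimers of the vinyl group form. Fallback, setting out from 17 and returning at 22: the ring is closed before sulfur is introduced.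
   - Alcohol 17 is esterified with 2-(bromomethyl)acrylic acid 18 (DCC, CH2Cl2, −20 °C, no DMAP) to give the 2-(bromomethyl)acrylate F10.
   - Ring-closing metathesis under the conditions of step 13 gives the 3-(bromomethyl)butenolide F11.
   - Thiophenol 19 with iPr2NEt (CH2Cl2, −20 °C) replaces the activated allylic bromide, directly or by two SN2′ events that end at the conjugated isomer, to give 22.

3. Step 10. Uncatalysed vinyl transfer or Lewis-acidic zinc and magnesium salts may erode the facial selectivity at C2 or open the epoxide. Fallback, setting out from 14 and returning at 17: the stereocentre is set by a catalytic asymmetric alkynylation and the alkyne is then half-reduced.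
   - Enal 14 with trimethylsilylacetylene, Zn(CH3)2 and the ProPhenol ligand enantiomer matched to Re-face attack (toluene, 0 °C) gives the silylated propargylic alcohol F12.
   - Tetrabutylammonium fluoride buffered with acetic acid (THF, 0 °C) gives the terminal propargylic alcohol F13.
   - Hydrogenation over Lindlar catalyst (Pd/CaCO3 poisoned with Pb(OAc)2) with quinoline (EtOAc, H2) gives 17.

**Further compounds**

F1 | step 14 | rac-(4E,8E,12E)-14-(TBS-oxy)-4,8,12-trimethyltetradeca-1,4,8,12-tetraen-3-ol (C13 vinyl carbinol) | CC(C)(C)[Si](C)(C)OC/C=C(\C)CC/C=C(\C)CC/C=C(\C)C(O)C=C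
F2 | step 14 | (11R,12R,13R)-erythro epoxy alcohol, vinyl analogue of 10 | CC(C)(C)[Si](C)(C)OC/C=C(\C)CC/C=C(\C)CC[C@H]1O[C@]1(C)[C@H](O)C=C
F3 | step 14 | (11R,12S,13S)-threo allylic acetate, C2 TBS ether | CC(C)(C)[Si](C)(C)OC/C=C(\C)CC/C=C(\C)CC[C@H]1O[C@]1(C)[C@@H](OC(C)=O)C=C
F4 | step 14 | (11R,12S,13S)-C2 allylic alcohol | OC/C=C(\C)CC/C=C(\C)CC[C@H]1O[C@]1(C)[C@@H](OC(C)=O)C=C
F5 | step 14 | (11R,12S,13S)-C2 enal | O=C/C=C(\C)CC/C=C(\C)CC[C@H]1O[C@]1(C)[C@@H](OC(C)=O)C=C
F6 | step 14 | (2R,11R,12S,13S)-C2 vinyl carbinol with C13 vinyl group | C=C[C@@H](O)/C=C(\C)CC/C=C(\C)CC[C@H]1O[C@]1(C)[C@@H](OC(C)=O)C=C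
F7 | step 14 | (2R,11R,12S,13S)-13-acetoxy-11,12-epoxycembra-1(14),3,7-trien-2-ol skeleton without C15–C17 (macrocyclic allylic alcohol) | O[C@H]1/C=C(\C)CC/C=C(\C)CC[C@H]2O[C@]2(C)[C@@H](OC(C)=O)C=C1
F8 | step 14 | propiolate ester of F7 | C#CC(=O)O[C@H]1/C=C(\C)CC/C=C(\C)CC[C@H]2O[C@]2(C)[C@@H](OC(C)=O)C=C1
F9 | step 14 | (1R,2S,11R,12S,13S)-17-(tributylstannyl) derivative of 23 (α-stannylmethylene lactone) | CCCC[Sn](CCCC)(CCCC)C=C1C(=O)O[C@H]2/C=C(\C)CC/C=C(\C)CC[C@H]3O[C@]3(C)[C@@H](OC(C)=O)C[C@H]12
F10 | step 13 | 2-(bromomethyl)acrylate ester of 17 (2R,11R,12S,13R) | C=C(CBr)C(=O)O[C@H](C=C)/C=C(\C)CC/C=C(\C)CC[C@H]1O[C@]1(C)[C@@H](OC(C)=O)CI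
F11 | step 13 | 3-(bromomethyl)butenolide analogue of 22 (2S,11R,12S,13R) | O=C1O[C@@H](/C=C(\C)CC/C=C(\C)CC[C@H]2O[C@]2(C)[C@@H](OC(C)=O)CI)C=C1CBr
F12 | step 10 | (2S,11R,12S,13R)-C2 (trimethylsilyl)ethynyl carbinol | C[Si](C)(C)C#C[C@@H](O)/C=C(\C)CC/C=C(\C)CC[C@H]1O[C@]1(C)[C@@H](OC(C)=O)CI
F13 | step 10 | (2S,11R,12S,13R)-C2 ethynyl carbinol | C#C[C@@H](O)/C=C(\C)CC/C=C(\C)CC[C@H]1O[C@]1(C)[C@@H](OC(C)=O)CI
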